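**Numbering.** Flavone numbering is used throughout: O1, C2, C3, C4, C4a, C5 to C8, C8a. Ring A is the benzo ring, ring C the pyranone, ring B the 3,4,5-trimethoxyphenyl group. Compounds 1 to 11 are defined in the steps and in the compound list.

## Analysis of the target

Cerosilin B (11) is 5,6,3',4',5'-pentamethoxyflavone: a 4H-chromen-4-one (ring A fused to ring C) with ring B on C2, methoxy groups on C5 and C6, and hydrogen on C7 and C8. The molecule has no stereocenter, so every selectivity question is one of regio- or chemoselectivity. The C5 methoxy group lies peri to the C4 carbonyl and is cleaved by Lewis acids through chelation. C2 is a vinylogous ester carbon that strong nucleophiles can open, and ring B is an electron-rich arene that is easily oxidised. The difficulty lies in ring A, where C4a, C5, C6 and C8a carry an acyl carbon and three oxygens. Closing ring C through O1 to C2 in the usual way would need a 2-hydroxy-5,6-dimethoxyaryl ketone, whose acyl group sits between two oxygens of a 1,2,4-trioxygenated benzene, a position that electrophilic acylation does not choose. The useful feature is that O1 on C8a stands para to the oxygen on C6. A free hydroxyl at C6 therefore makes C8a the para carbon of a phenol, which is where a two-electron oxidation places positive charge. The plan is to form O1 to C8a by oxidation, so that ring A needs only the 2,3-dioxygenation of a simple benzoate such as 1.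

## Retrosynthetic reasoning

**11 to 10.** The first cut is the O-methyl bond at C6. It exposes the C6 phenol in 10, which is the group the ring-closing oxidation needs and leaves unchanged. In the forward direction, 10 has a single hydroxyl that is not chelated to the carbonyl, so a plain etherification finishes the synthesis.

**10 to 7.** The strategic cut is O1 to C8a. Cutting O1 to C2 instead would demand the trioxygenated ring A described above, whereas cutting at C8a removes that oxygen from the precursor. Ring A of 7 is then a 3-hydroxy-2-methoxybenzoyl group, and the tether is an ordinary 1,3-diketone. The forward reaction has to do three things.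
- It must remove two electrons and a proton from the phenol of 7 to give phenoxonium ion 8, and not oxidise ring B or the enol.
- The diketone oxygen on C2 must add to C8a and not to the methoxy-bearing C5, which the tether can also reach.
- Dienone 9 must aromatise to 10 before 10 is oxidised further.

**7 to 6.** The phenol is masked as a benzyl ether. This keeps an acidic hydroxyl out of the enolate chemistry that builds the diketone, and hydrogenolysis later frees it without touching the methyl ethers.

**6 to 4 and 5.** The C3 to C4 bond is cut, which is a Claisen disconnection between the ring A ester 4 and the methyl ketone 5. This polarity puts all of ring B together with C2 and C3 into a purchased ketone. The opposite cut, C2 to C3, would need a ring A methyl ketone that is not a catalogue compound. In the forward reaction only 5 can enolise, and deprotonation of the product diketone drives the condensation.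

**4 to 3 to 1 and 2.** The two ether bonds of ring A are cut in turn. In 1 the 2-hydroxyl is hydrogen-bonded to the ester and conjugated with it, so the 3-hydroxyl should take the benzyl group from 2 first to give 3. The remaining hydroxyl is then methylated to give 4.

## Alternatives that were turned down

**Alternative 1:** one-carbon ring expansion of a benzofuran. The disconnection removes C3 from ring C, leading back to the silyl enol ether A2 of a 2-arylbenzofuran-3-one. In the forward key step a dibromo-substituted carbene, generated from bromoform A3 with a tertiary alkoxide, cyclopropanates the enol ether double bond of A2. The adduct opens with loss of bromide and the silyl group to give the 3-bromoflavone A1, which must then be debrominated.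
- For it: carbene addition to silyl enol ethers and opening of the dihalocyclopropane is a well-understood sequence in carbocycles. The position of the inserted carbon is not in doubt, and the bromide in A1 would be a handle for analogues. On mechanistic security of the key step this alternative is stronger than the chosen route.
- Against it: A2 already contains the ring oxygen on the future C8a, so ring A must again come from a trioxygenated benzene with the acyl carbon between two oxygens. The parent 2-arylbenzofuranone is prone to air oxidation at C2. A halogen is introduced only to be removed, and the alkoxide base can open the pyranone of A1.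
- Comparison: the chosen route reaches its precursor 7 in four standard steps from a 2,3-dioxygenated benzoate and carries no atom that has to be deleted.

**Alternative 2:** construction of ring B. The disconnection cuts C2' to C3' and C5' to C6', leading to the chromon-2-yl vinamidinium salt A5 and 1,3-dimethoxyacetone A6. In the forward key step the doubly enolisable ketone A6 condenses twice with A5 under a strong alkoxide base, with loss of two molecules of the secondary amine, to give the 4'-phenol A4, which is then methylated.
- For it: the [3+3] condensation of vinamidinium salts with ketones to give phenols has close relatives. Rings A and C are already in place, so there is no regiochemical question about the heterocycle, a point on which it is stronger than the chosen route.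
- Against it: it builds a ring that can be bought as the ketone 5. A5 requires a 5,6-dimethoxychromone with a two-carbon acid side chain, so the ring A problem is untouched and several steps are added. The base meets an electrophilic C2 made more so by the iminium group.
- Comparison: in step economy it is clearly behind. The chosen route spends its effort on the one bond that simplifies ring A.

**Alternative 3:** benzannulation of ring A on a pyranone. The disconnection cuts C6 to C7 and C7 to C8, leading to the 2-methyl-3-(methoxyacetyl)pyranone A8 and DMF dimethyl acetal A9 as the source of C7. In the forward key step A9 condenses with the acidic methyl group and with the methylene of the methoxyacetyl group, the secondary amine is lost, and the ring aromatises to the 5-hydroxy-6-methoxyflavone A7. Methylation of the chelated 5-hydroxyl would complete the target.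
- For it: like the chosen route it avoids a trioxygenated arene. It is redox-neutral, so over-oxidation cannot occur, and the positions of the two ring A oxygens are fixed by the connectivity of A8. On these points it is as strong or stronger.
- Against it: A8 is a trisubstituted pyranone that needs its own multistep synthesis, with an open question of 4-pyranone against 2-pyranone closure. Both acidic sites can each take up one molecule of A9, giving a bis-enamine that cannot close. The final methylation is at a hydrogen-bonded hydroxyl.
- Comparison: the chosen route has a precursor made from catalogue compounds by textbook reactions, so that only the ring closure is uncertain.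

Key step: step 5

Remark on the chemistry: 1 is bought as the methyl ester, which is a catalogue compound. Diketones 6 and 7 are drawn as diketo tautomers although they should exist mainly as chelated enols. Dienone 9 would form as a racemate at C8a, and that center is lost on aromatisation.

## Route

Step 1
Reactants: 1 methyl 2,3-dihydroxybenzoate; 2 benzyl bromide
Product: 3 methyl 3-(benzyloxy)-2-hydroxybenzoate
Conditions: BnBr (1.05 equiv), K2CO3 (1.1 equiv), acetone, reflux
Reagents that add atoms: benzyl bromide (2), BrCc1ccccc1
Why: Williamson etherification; the 2-hydroxyl is tied up in a hydrogen bond to the ester carbonyl and its oxygen is conjugated with the ester, so the 3-oxygen should be the more nucleophilic site, and one equivalent of halide limits double alkylation.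

Step 2
Reactants: 3 methyl 3-(benzyloxy)-2-hydroxybenzoate
Product: 4 methyl 3-(benzyloxy)-2-methoxybenzoate
Conditions: MeI (2 equiv), K2CO3 (2 equiv), DMF, 50 °C
Reagents that add atoms: iodomethane, CI
Why: Williamson O-methylation of the only remaining hydroxyl; the polar solvent and gentle heating overcome the hydrogen bond of the salicylate-type phenol.

Step 3
Reactants: 4 methyl 3-(benzyloxy)-2-methoxybenzoate; 5 3',4',5'-trimethoxyacetophenone
Product: 6 1-[3-(benzyloxy)-2-methoxyphenyl]-3-(3,4,5-trimethoxyphenyl)propane-1,3-dione
Conditions: NaH (3 equiv), THF, reflux; then 1 M HCl, 0 °C
Reagents that add atoms: none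
Why: crossed Claisen condensation of the sodium enolate of 5 with the non-enolisable ester 4; deprotonation of the 1,3-diketone as it forms makes the acylation irreversible, and the benzyl and methyl ethers are inert to the base.

Step 4
Reactants: 6 1-[3-(benzyloxy)-2-methoxyphenyl]-3-(3,4,5-trimethoxyphenyl)propane-1,3-dione
Product: 7 1-(3-hydroxy-2-methoxyphenyl)-3-(3,4,5-trimethoxyphenyl)propane-1,3-dione
Conditions: H2 (1 atm), 10% Pd/C, EtOAc, rt
Reagents that add atoms: none
Why: catalytic hydrogenolysis of an aryl benzyl ether; under one atmosphere in a non-acidic solvent the conjugated diaryl diketone and the methyl ethers should be reduced far more slowly than the benzylic C-O bond is cleaved.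

Step 5
Reactants: 7 1-(3-hydroxy-2-methoxyphenyl)-3-(3,4,5-trimethoxyphenyl)propane-1,3-dione
Product: 10 6-hydroxy-5-methoxy-2-(3,4,5-trimethoxyphenyl)-4H-chromen-4-one, via phenoxonium ion 8 (not isolated), via ring-closed 8aH-dienone 9 (not isolated)
Conditions: undivided cell, graphite anode, Pt cathode, constant current (about 2 mA cm-2), 2.1 F mol-1, Bu4NBF4 (0.1 M), (CF3)2CHOH, 0.01 M in 7, 20 °C, N2
Reagents that add atoms: none
Why: Proposed new method: the guaiacol-type phenol of ring A is the most easily oxidised group of neutral 7 (no base is added, so the diketone stays un-ionised and ring B keeps the higher potential of an acylated arene), and loss of two electrons and one proton at the anode gives phenoxonium ion 8 with positive charge at C5, C7 and C8a. The oxygen on C2 (enol hydroxyl or carbonyl oxygen of the diketo form) adds to C8a, closing ring C as a six-membered ring in a 6-exo-trig sense with respect to the C8=C8a bond of the quinoid cation, and the cross-conjugated dienone 9 loses the C8a proton and aromatises to 10, so no stereocenter remains. The closest known reactions are anodic and hypervalent-iodine oxidations of phenols with intramolecular oxygen capture at the para carbon, oxidative closure of 2,3'-dihydroxybenzophenones to xanthones, and anodic dehydrogenative lactonisation of biaryl-2-carboxylic acids; closure of a pyranone by a diketone oxygen onto an unsubstituted para carbon has not been shown. The step needs selectivity between C8a and the methoxy-bearing C5, both within reach of the tether: the C5 adduct would be a mixed ketal of a vinylogous acid and should re-ionise to 8 in the acidic solvent, whereas 9 aromatises irreversibly, so the system should drain to 10, and C7 cannot be reached without a bridged ring. The fluorinated alcohol stabilises 8, does not compete as a nucleophile and breaks the enol chelate, and high dilution disfavours carbon-carbon coupling of phenoxyl radicals. O1 of 10 is a vinylogous ester oxygen and donates only weakly, but 10 is still a para-oxygenated phenol, so the charge is held near 2.1 F per mole at low current density to avoid further oxidation.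

Step 6
Reactants: 10 6-hydroxy-5-methoxy-2-(3,4,5-trimethoxyphenyl)-4H-chromen-4-one
Product: 11 Cerosilin B, 5,6-dimethoxy-2-(3,4,5-trimethoxyphenyl)-4H-chromen-4-one
Conditions: MeI (1.5 equiv), K2CO3 (2 equiv), acetone, reflux
Reagents that add atoms: iodomethane, CI
Why: Williamson O-methylation of the single, non-chelated C6 hydroxyl; the pyranone and the other methyl ethers are stable to carbonate.

## Compound list

1 | methyl 2,3-dihydroxybenzoate | COC(=O)c1cccc(O)c1O | starting material
2 | benzyl bromide | BrCc1ccccc1 | starting material
3 | methyl 3-(benzyloxy)-2-hydroxybenzoate | COC(=O)c1cccc(OCc2ccccc2)c1O | intermediate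
4 | methyl 3-(benzyloxy)-2-methoxybenzoate | COC(=O)c1cccc(OCc2ccccc2)c1OC | intermediate
5 | 3',4',5'-trimethoxyacetophenone | CC(=O)c1cc(OC)c(OC)c(OC)c1 | starting material
6 | 1-[3-(benzyloxy)-2-methoxyphenyl]-3-(3,4,5-trimethoxyphenyl)propane-1,3-dione | COc1c(OCc2ccccc2)cccc1C(=O)CC(=O)c1cc(OC)c(OC)c(OC)c1 | intermediate
7 | 1-(3-hydroxy-2-methoxyphenyl)-3-(3,4,5-trimethoxyphenyl)propane-1,3-dione | COc1c(O)cccc1C(=O)CC(=O)c1cc(OC)c(OC)c(OC)c1 | intermediate
8 | phenoxonium ion of 7 (loss of two electrons and the phenolic proton, drawn with the charge on C8a) | COC1=C(C(=O)CC(=O)c2cc(OC)c(OC)c(OC)c2)[CH+]C=CC1=O | intermediate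
9 | 5-methoxy-2-(3,4,5-trimethoxyphenyl)-8aH-chromene-4,6-dione (racemic at C8a) | COC1=C2C(=O)C=C(c3cc(OC)c(OC)c(OC)c3)OC2C=CC1=O | intermediate
10 | 6-hydroxy-5-methoxy-2-(3,4,5-trimethoxyphenyl)-4H-chromen-4-one | COc1cc(-c2cc(=O)c3c(OC)c(O)ccc3o2)cc(OC)c1OC | intermediate
11 | Cerosilin B, 5,6-dimethoxy-2-(3,4,5-trimethoxyphenyl)-4H-chromen-4-one | COc1cc(-c2cc(=O)c3c(OC)c(OC)ccc3o2)cc(OC)c1OC | target

## Step count and risk

Total: 6 steps. Longest linear sequence: 6 steps (1 to 3 to 4 to 6 to 7 to 10 to 11); 2 and 5 enter as purchased compounds.

**Step 5 (key step, proposed new method).** Four processes could defeat it.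
- Capture of the cation at the methoxy-bearing C5 instead of C8a, if the resulting ketal does not revert.
- Further oxidation of 10 once it has formed, because its para oxygen keeps its potential close to that of 7.
- Carbon-carbon coupling of phenoxyl radicals before the second electron is removed.
- Electron transfer from the diketone enol instead of the phenol.

Fallback, by known chemistry and with a change of approach: the oxygen is first installed on C8a and the ring is then closed by classical dehydration. It sets out from 7. Teuber oxidation with (KSO3)2NO in KH2PO4-buffered aqueous acetone should convert the para-unsubstituted phenol into the acylquinone 2-methoxy-3-[3-oxo-3-(3,4,5-trimethoxyphenyl)propanoyl]cyclohexa-2,5-diene-1,4-dione F1. Reduction in the work-up with aqueous Na2S2O4 should give 1-(3,6-dihydroxy-2-methoxyphenyl)-3-(3,4,5-trimethoxyphenyl)propane-1,3-dione F2. Its hydroxyl ortho to the acyl group should then cyclise with loss of water in AcOH with catalytic H2SO4 at 60 °C. The sequence returns to the route at 10.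

**Step 1.** Loss of regioselectivity is the concern. Proton exchange within the catechol monoanion could lead to alkylation at the 2-oxygen or to double benzylation.

Fallback: protect both hydroxyls and then deprotect one selectively. From 1, excess 2 and K2CO3 in DMF would give methyl 2,3-bis(benzyloxy)benzoate F3. MgBr2·OEt2 in toluene and ether at reflux should then cleave only the benzyl ether ortho to the ester through a magnesium chelate. This returns to the route at 3.

**Step 3.** The acylation may be incomplete because the ester is flanked by an ortho methoxy group and is electron-rich. Ketone 5 may then undergo self-condensation, or the diketone may cleave by a retro-Claisen reaction during a slow reaction.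

Fallback: use a more reactive acyl donor under soft enolisation. From 4, LiOH in aqueous THF would give 3-(benzyloxy)-2-methoxybenzoic acid F4. (COCl)2 with catalytic DMF in CH2Cl2 would give 3-(benzyloxy)-2-methoxybenzoyl chloride F5. C-acylation of 5 with F5 in the presence of MgBr2·OEt2 and i-Pr2NEt in CH2Cl2 returns to the route at 6.

**Step 4.** Over-reduction of an aryl ketone or of the enol double bond could accompany debenzylation if the benzylic cleavage is slow.

Fallback: change the order so that no ketone is present during hydrogenation. From 4, H2 and Pd/C in EtOAc would give methyl 3-hydroxy-2-methoxybenzoate F6. Its phenoxide is meta to the ester and should not shut down acylation, so condensation with 5 using LiN(SiMe3)2 (3.3 equiv) in THF from -78 °C to rt, followed by acidic work-up, returns to the route at 7.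

## Further compounds

F1 | step 5 | 2-methoxy-3-[3-oxo-3-(3,4,5-trimethoxyphenyl)propanoyl]cyclohexa-2,5-diene-1,4-dione | COC1=C(C(=O)CC(=O)c2cc(OC)c(OC)c(OC)c2)C(=O)C=CC1=O
F2 | step 5 | 1-(3,6-dihydroxy-2-methoxyphenyl)-3-(3,4,5-trimethoxyphenyl)propane-1,3-dione | COc1c(O)ccc(O)c1C(=O)CC(=O)c1cc(OC)c(OC)c(OC)c1
F3 | step 1 | methyl 2,3-bis(benzyloxy)benzoate | COC(=O)c1cccc(OCc2ccccc2)c1OCc1ccccc1
F4 | step 3 | 3-(benzyloxy)-2-methoxybenzoic acid | COc1c(OCc2ccccc2)cccc1C(=O)O
F5 | step 3 | 3-(benzyloxy)-2-methoxybenzoyl chloride | COc1c(OCc2ccccc2)cccc1C(=O)Cl
F6 | step 4 | methyl 3-hydroxy-2-methoxybenzoate | COC(=O)c1cccc(O)c1OC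
A1 | alternative 1 | 3-bromo-5,6-dimethoxy-2-(3,4,5-trimethoxyphenyl)-4H-chromen-4-one | COc1cc(-c2oc3ccc(OC)c(OC)c3c(=O)c2Br)cc(OC)c1OC
A2 | alternative 1 | 4,5-dimethoxy-2-(3,4,5-trimethoxyphenyl)-3-[(trimethylsilyl)oxy]-1-benzofuran | COc1cc(-c2oc3ccc(OC)c(OC)c3c2O[Si](C)(C)C)cc(OC)c1OC
A3 | alternative 1 | bromoform | BrC(Br)Br
A4 | alternative 2 | 2-(4-hydroxy-3,5-dimethoxyphenyl)-5,6-dimethoxy-4H-chromen-4-one | COc1cc(-c2cc(=O)c3c(OC)c(OC)ccc3o2)cc(OC)c1O
A5 | alternative 2 | N-[3-(dimethylamino)-2-(5,6-dimethoxy-4-oxo-4H-chromen-2-yl)prop-2-en-1-ylidene]-N-methylmethanaminium hexafluorophosphate | CN(C)C=C(C=[N+](C)C)c1cc(=O)c2c(OC)c(OC)ccc2o1.F[P-](F)(F)(F)(F)F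
A6 | alternative 2 | 1,3-dimethoxyacetone | COCC(=O)COC
A7 | alternative 3 | 5-hydroxy-6-methoxy-2-(3,4,5-trimethoxyphenyl)-4H-chromen-4-one | COc1ccc2oc(-c3cc(OC)c(OC)c(OC)c3)cc(=O)c2c1O
A8 | alternative 3 | 3-(methoxyacetyl)-2-methyl-6-(3,4,5-trimethoxyphenyl)-4H-pyran-4-one | COCC(=O)c1c(C)oc(-c2cc(OC)c(OC)c(OC)c2)cc1=O
A9 | alternative 3 | N,N-dimethylformamide dimethyl acetal | COC(OC)N(C)C
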